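The two 3-methyl-6-isopropylcyclohex-2-enyl rings on C3' and C5' are identical, so one ring synthon is made once and used twice. In each ring the aryl-bearing allylic CH is read as a former enone carbonyl, which makes the ring a disguised piperitone. A Robinson-type [3+3] annulation of methyl vinyl ketone with ethyl 2-isopropylacetoacetate forms the C(iPr)–CH2 bond (Michael) and the C(Me)=CH bond (aldol condensation) in one operation, the ester leaving as CO2. The labile isopropyl stereocentre is then fixed by dynamic kinetic resolution, and double Friedel–Crafts allylation of 2',4',6'-trihydroxychalcone relays it to both benzylic carbons.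

Key step: step 1

Assumption: ethyl 2-isopropylacetoacetate and 2',4',6'-trihydroxychalcone (pinocembrin chalcone) are taken as catalogue compounds.

Step 1
Reactants: 1 ethyl 2-isopropylacetoacetate (ethyl 2-acetyl-3-methylbutanoate, racemic); 2 methyl vinyl ketone (but-3-en-2-one)
Product: 6 rac-piperitone (3-methyl-6-(propan-2-yl)cyclohex-2-en-1-one), via Michael adduct 3 (not isolated), via keto ester 4 (not isolated), via keto acid 5 (not isolated)
Conditions: KOH (0.1 equiv), EtOH, 0 °C to rt; then 2 M aq. KOH (3 equiv), reflux; then aq. HCl to pH 2, 50 °C
Reagents that add atoms: none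
Why: The doubly activated C2 enolate of 1 adds to the β-carbon of 2 (Michael) to give 3 and so forms the C5–C6 bond of the future ring; hydroxide then enolises the acetyl CH3 of 3, which attacks the side-chain methyl ketone and, after E1cB dehydration, forms the C2=C3 bond in 4, and saponification with loss of CO2 through 5 gives 6. The closest known reaction type is the Robinson-type Michael/aldol-condensation annulation of an α-alkylacetoacetate with methyl vinyl ketone, the classical entry to piperitone, used here in its [3+3] sense (methyl vinyl ketone supplies three ring carbons and the ring methyl). The ring closes by a 6-(enolendo)-exo-trig aldol addition. C6 becomes a stereocentre only on protonation after decarboxylation and is formed racemic on purpose, because it is α to the carbonyl and is set under catalyst control in step 2. The step needs Michael addition at the isopropyl-bearing carbon only, which the ester secures by making it the sole acidic site, and closure by the acetyl CH3 onto the unhindered side-chain carbonyl instead of the side-chain CH3 onto the acetyl carbonyl, which is shielded by the adjacent quaternary carbon.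

Step 2
Reactants: 6 rac-piperitone
Product: 7 (1S,6R)-cis-piperitol ((1S,6R)-3-methyl-6-(propan-2-yl)cyclohex-2-en-1-ol)
Conditions: H2 (8 atm), trans-RuCl2[(S)-binap][(R,R)-dpen] (0.5 mol %), t-BuOK (5 mol %), i-PrOH, 25 °C
Reagents that add atoms: none
Why: Ketone-selective asymmetric hydrogenation with dynamic kinetic resolution (Noyori type): t-BuOK equilibrates the C6 epimers of 6 through the enolate while the BINAP/diamine divalent-ruthenium hydride reduces only C=O and should take the (6R)-ketone faster, adding hydride anti to the isopropyl group to set C1 as S (cis), the sense being assigned by analogy with 2-isopropylcyclohexanone, whose reduction product with this catalyst antipode has the same spatial arrangement.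

Step 3
Reactants: 7 (1S,6R)-cis-piperitol (2.4 equiv); 8 2',4',6'-trihydroxychalcone
Product: 10 neolinderachalcone, via mono-adduct 9 (not isolated)
Conditions: p-TsOH·H2O (0.2 equiv), MgSO4, CH2Cl2–THF (4:1), 0 °C to rt
Reagents that add atoms: none
Why: Friedel–Crafts allylation through an SN1 path: acid ionises 7 to the 3-methyl-6-isopropylcyclohex-2-enyl cation (C1 stereocentre erased, C6 kept), which the equivalent nucleophilic positions C3' and C5' of 8 attack in turn at the secondary allyl terminus on the face anti to the neighbouring isopropyl group, so each new benzylic centre is set R and trans to isopropyl by the C6 stereocentre while the C(Me)=CH alkene stays in its more substituted position.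

Compound list
1 | ethyl 2-isopropylacetoacetate (ethyl 2-acetyl-3-methylbutanoate, racemic) | CCOC(=O)C(C(C)C)C(C)=O | starting material
2 | methyl vinyl ketone (but-3-en-2-one) | CC(=O)C=C | starting material
3 | ethyl 2-acetyl-2-isopropyl-5-oxohexanoate (Michael adduct, racemic) | CCOC(=O)C(CCC(C)=O)(C(C)C)C(C)=O | intermediate
4 | ethyl 4-methyl-2-oxo-1-(propan-2-yl)cyclohex-3-ene-1-carboxylate (keto ester, racemic) | CCOC(=O)C1(C(C)C)CCC(C)=CC1=O | intermediate
5 | 4-methyl-2-oxo-1-(propan-2-yl)cyclohex-3-ene-1-carboxylic acid (keto acid, racemic) | OC(=O)C1(C(C)C)CCC(C)=CC1=O | intermediate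
6 | rac-piperitone (3-methyl-6-(propan-2-yl)cyclohex-2-en-1-one) | CC1=CC(=O)C(C(C)C)CC1 | intermediate
7 | (1S,6R)-cis-piperitol ((1S,6R)-3-methyl-6-(propan-2-yl)cyclohex-2-en-1-ol) | CC1=C[C@@H](O)[C@@H](C(C)C)CC1 | intermediate
8 | 2',4',6'-trihydroxychalcone ((E)-3-phenyl-1-(2,4,6-trihydroxyphenyl)prop-2-en-1-one) | O=C(/C=C/c1ccccc1)c1c(O)cc(O)cc1O | starting material
9 | mono-adduct, (E)-1-{2,4,6-trihydroxy-3-[(1R,6R)-3-methyl-6-(propan-2-yl)cyclohex-2-en-1-yl]phenyl}-3-phenylprop-2-en-1-one | CC1=C[C@H](c2c(O)cc(O)c(C(=O)/C=C/c3ccccc3)c2O)[C@@H](C(C)C)CC1 | intermediate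
10 | neolinderachalcone, (E)-1-{2,4,6-trihydroxy-3,5-bis[(1R,6R)-3-methyl-6-(propan-2-yl)cyclohex-2-en-1-yl]phenyl}-3-phenylprop-2-en-1-one | CC1=C[C@H](c2c(O)c(C(=O)/C=C/c3ccccc3)c(O)c([C@H]3C=C(C)CC[C@@H]3C(C)C)c2O)[C@@H](C(C)C)CC1 | target

Total step count: 3. Longest linear sequence: 3 steps (1 → 6 → 7 → 10).

Steps most likely to fail

Step 2. Racemisation at C6 may be too slow relative to hydrogenation, or the catalyst may discriminate the two ketone enantiomers poorly, because the vinyl and CH(iPr) flanks differ less than in a saturated 2-alkylcyclohexanone; either would lower the optical purity. If the sense of induction proves opposite, the enantiomeric catalyst is used. Fallback, setting out from 6 and returning at 7: racemic 6 is reduced 1,2- and cis-selectively with LiBH(s-Bu)3 (THF, −78 °C, equatorial attack, aqueous work-up) to racemic cis-piperitol F3. Lipase-mediated transesterification (Amano lipase PS, vinyl acetate, MTBE, 30 °C, stopped near half conversion) should acylate the (1S,6R)-enantiomer, by the empirical lipase rule for secondary alcohols with the isopropyl-bearing ring carbon as the large group. This gives (1S,6R)-cis-piperityl acetate F4, which is separated from the unreacted (1R,6S)-alcohol by chromatography. Methanolysis (K2CO3 cat., MeOH, rt) returns 7.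

Step 3. Acid may cyclise the 2',6'-dihydroxychalcone to a flavanone by oxa-Michael addition, or add a phenol to the ring alkene. Optical purity may also be lost if the cation is deprotonated to achiral α-terpinene and reprotonated. Any minor-enantiomer unit should end up mainly in a separable diastereomer of the bis-adduct. Fallback, setting out from 7 and returning at 10: the same acid-catalysed double allylation is run on commercial 2',4',6'-trihydroxyacetophenone, which cannot cyclise, to give 3',5'-bis[(1R,6R)-3-methyl-6-(propan-2-yl)cyclohex-2-en-1-yl]-2',4',6'-trihydroxyacetophenone F5. Claisen–Schmidt condensation of F5 with benzaldehyde (excess KOH, aq. EtOH, rt, cold HCl work-up) then builds the cinnamoyl group under basic conditions that leave the ring alkenes untouched and gives 10.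

Step 1. The quaternary keto ester 3 may lose its acetyl group by retro-Claisen cleavage, close onto the ester in a Claisen sense, or resist hydrolysis at the hindered ester stage 4. Fallback, setting out from 2 and returning at 6: 2 is combined with catalogue 3-isopropylpentane-2,4-dione in the same one-pot regime (K2CO3 cat., EtOH, rt; then 2 M aq. KOH, reflux; HCl work-up). Michael addition gives 3-acetyl-3-isopropylheptane-2,6-dione F1. Hydroxide then removes one acetyl group by retro-Claisen cleavage, now the designed loss of the activating group, to give 3-isopropylheptane-2,6-dione F2. Aldol condensation of the C1 methyl onto the unhindered C6 carbonyl closes the ring to 6, so both ring bonds still arise in one operation.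

Further compounds
F1 | step 1 | 3-acetyl-3-isopropylheptane-2,6-dione | CC(=O)CCC(C(C)C)(C(C)=O)C(C)=O
F2 | step 1 | 3-isopropylheptane-2,6-dione (racemic) | CC(=O)CCC(C(C)C)C(C)=O
F3 | step 2 | rac-cis-piperitol (racemate, (1S,6R)-enantiomer drawn) | CC1=C[C@@H](O)[C@@H](C(C)C)CC1
F4 | step 2 | (1S,6R)-cis-piperityl acetate ((1S,6R)-3-methyl-6-(propan-2-yl)cyclohex-2-en-1-yl acetate) | CC1=C[C@@H](OC(C)=O)[C@@H](C(C)C)CC1
F5 | step 3 | 3',5'-bis[(1R,6R)-3-methyl-6-(propan-2-yl)cyclohex-2-en-1-yl]-2',4',6'-trihydroxyacetophenone | CC1=C[C@H](c2c(O)c(C(C)=O)c(O)c([C@H]3C=C(C)CC[C@@H]3C(C)C)c2O)[C@@H](C(C)C)CC1
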